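(Readings and results are calculated with made-up constants, noise included.)

Late in the west run the target stood at 49.5% after 8.00 h, close to the 50.0% of the starting material that the coupling partner can match, so the coupling partner is the limiting reagent. In a shorter flask the question is how many turnovers each working catalyst makes.

| flask | starting material | coupling partner | free catalyst | impurity | temperature | remark | time |
|---|---|---|---|---|---|---|---|
| west | 0.80 M | 0.40 M | 0.40 mM | 0.14 mM | 15 °C | run made earlier |  |
| north-west | 0.80 M | 0.40 M | 0.40 mM | 0.56 mM | 50 °C | run made earlier |  |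
| Tuesday's | 0.80 M | 0.400 M | 0.40 mM | 0.28 mM | 40 °C |  | 2.0 h |
| Friday's | 0.80 M | 0.400 M | 0.40 mM | 0.28 mM | 80 °C |  | 2.0 h |
| Wednesday's | 0.80 M | 0.400 M | 0.40 mM | 0.28 mM | 60 °C |  | 2.0 h |
| Saturday's | 0.80 M | 0.400 M | 0.40 mM | 0.28 mM | 20 °C |  | 2.0 h |

west run (percent of the starting material charged): time / h: target / % = 0.500: 7.3; 1.00: 13.2; 2.50: 30.8; 3.00: 35.3; 5.00: 47.0; 6.00: 49.0; 8.00: 49.5

north-west run (percent of the starting material charged): time / min: target / % = 8.00: 0; 12.0: 0.1; 15.0: 0.2; 25.0: 0; 40.0: 1.0; 60.0: 0.4; 90.0: 0.5

(standard deviation of a reading: 0.3 percentage points)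



1. the flask with the highest amount of target, in percent of the starting material charged ("all alike" if they lie within 1.5 percentage points) (Tuesday's / Friday's / Wednesday's / Saturday's / all alike)
2. final target, as a percentage of the starting material charged, in Tuesday's
3. final target, as a percentage of the starting material charged, in Friday's
4. final target, as a percentage of the starting material charged, in Wednesday's
5. final target, as a percentage of the starting material charged, in Saturday's

I counted turnovers. Let L be the live catalyst, the free catalyst charged minus the impurity charged, taken one to one. West had L = 0.260 mM, and its 30.8% at 2.50 h gives n = 379 h⁻¹, the turnover rate, target made per live catalyst per hour.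

I then took the settings in turn. By hand, raising the impurity from 0.14 mM to 0.28 mM cuts L to 0.120 mM, about half of west's. The readings support the one-to-one count as far as they go: north-west, charged with more impurity than catalyst, had a highest reading of 1.0%.

By hand, the time of 2.0 h at west's n allows 758 turnovers per live catalyst, while using up the coupling partner takes 3330. That count gives 11.4% of target.

Temperature would have to supply the rest, a factor of 4.40 in n to reach the ceiling. By hand I expected a warmer flask to turn faster, but north-west, the warmer run, was charged with more impurity than catalyst, so the runs give n at one temperature. I committed to 11.4% at west's n and left the temperature effect unread.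

The forecast gave 18% for Saturday's, 45% for Tuesday's, 49.5% for Wednesday's and 48% for Friday's, with Wednesday's on top, holding the hot flasks at the ceiling “unless the catalyst dies when hot, which is untested”.

The flasks gave 16.8% in Saturday's, 23.7% in Tuesday's, 14.9% in Wednesday's and 6.90% in Friday's.

    free catalyst + impurity → spent catalyst (k = 170 M⁻¹ s⁻¹, Ea = 46.0 kJ mol⁻¹)
    starting material + free catalyst ⇌ catalyst intermediate A (K = 2.00 M⁻¹, k = 0.810 M⁻¹ s⁻¹, Ea = 39.0 kJ mol⁻¹, ΔH = −90.0 kJ mol⁻¹)
    catalyst intermediate A ⇌ catalyst intermediate B (K = 1.80, k = 0.790 s⁻¹, Ea = 73.0 kJ mol⁻¹, ΔH = −12.0 kJ mol⁻¹)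
    catalyst intermediate C → free catalyst + target (k = 0.950 s⁻¹, Ea = 66.0 kJ mol⁻¹)
    coupling partner + catalyst intermediate B → catalyst intermediate C (k = 3.50 M⁻¹ s⁻¹, Ea = 47.0 kJ mol⁻¹)
    (constants at 20 °C)

On the same L, Tuesday's, the highest, ran at n = 791 h⁻¹, and Friday's ran at 230 h⁻¹, slower than west's 379 h⁻¹. A neighbour of Friday's, charged with 6.8 × 10⁻⁴ M of free catalyst, has L = 0.400 mM, so Friday's n gives 23.0% of target. That neighbour gave 18.8%, which is n = 188 h⁻¹, and it kept 62% of its coupling partner.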